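(The rate constants were drawn at random within sensible limits; the flask was simulated.)

The chemist planning the next run of this flask has two levers, more days or more Z.

X 20 mM; Z 19.0 mM; time 6.0 d

    X ⇌ G (K1 = 0.521, k1 = 8.17 × 10⁻⁵ s⁻¹)
    G ⇌ L (K2 = 24.3, k2 = 5.76 × 10⁻⁵ s⁻¹)
    Z + G → Z.G (k3 = 4.55 × 10⁻⁵ M⁻¹ s⁻¹)
    Z → J (k4 = 6.99 × 10⁻⁶ s⁻¹)
    X + Z → X.Z (k5 = 3.92 × 10⁻⁴ M⁻¹ s⁻¹)

- part of the X that has turned into other species by 6.0 d (G does not count)
- how much X.Z there is at 6.0 d, in percent of the X charged
- how much G there is at 6.0 d, in percent of the X charged

- in a conversion G counts as not yet reacted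
- apart from G, what has gone from X into another species counts as reacted, even if it can come back
- run time (flask): 6.0 d

Follow one molecule of X: it is caught by Z at the pseudo-first-order rate r, which is 7.45 × 10⁻⁶ s⁻¹ with Z as charged, or it goes to G at 8.17 × 10⁻⁵ s⁻¹. From G it returns to X with a chance of 73.1 %; otherwise it passes to L. I leave Z.G out because the half-life of G by its forward step to L alone, 0.14 d, is shorter than by the step to Z.G with Z as charged, 9.3 d. Counting the returns, the leak rate w, the forward rate to G times the chance of not coming back, is 2.19 × 10⁻⁵ s⁻¹.

L returns at 2.37 × 10⁻⁶ s⁻¹, slower than w, so I count it as final. I take the molecule to spend the balance share, one part in (one plus K), of its time as X, where K is the constant of X ⇌ G, so: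

life of the molecule before its fate = (one plus K) / (r + w) = 0.599 d

Z met during that life, thinned by its reaction to J = 14.0 mM

chance of capture = r / (r + w), with r taken at that Z, = 19.9 %

This omits the Z taken by X, although at the start Z goes to J at 0.89 times that rate. The run is ten times that life, and the half-life of Z by its step to J alone, 1.1 d, is shorter than the run, so I would leave the time as it is and raise the charge of Z.

The forecast gave a conversion of 91.2 %, X.Z 17 % and G 3 %, on the ground that “Z decays to J within a few days”. The simulation of this flask gives a conversion of 91.6 %, X.Z 20.1 % and G 2.89 %.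

Now take the neighbouring flask, charged with 48 mM of Z. In this reckoning the leak stays at 2.19 × 10⁻⁵ s⁻¹, while r as charged becomes 1.88 × 10⁻⁵ s⁻¹. The molecule meets 38.1 mM of Z on average, so its chance of capture is 40.5 %. The simulated neighbouring flask holds 41.4 % of the X charged as X.Z at 6.00 d.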